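**Retrosynthetic overview**
1. Ring C is closed last: target 23 ⇐ oxa-Michael closure of the 2′-hydroxychalcone 21 ⇐ Claisen–Schmidt union of ketone 20 (ring A) and aldehyde 15 (ring B carrying the chromene).
2. Ketone 20 ⇐ aromatic Claisen [3,3] rearrangement of the 1,1-dimethylallyl ether 18, which puts the prenyl group at the future C8.
3. Aldehyde 15 ⇐ diol 13 (dehydration of the tertiary alcohol) ⇐ formylation of bromide 11 ⇐ aryl–CH2 bond made by opening methyl (R)-glycidate 8 with the Grignard reagent from iodide 7; the carbinol centre is bought in 8.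
4. Chromene 7 ⇐ aryl propargyl ether 3 by the key thermal cascade: [3,3] Claisen rearrangement, [1,5]-H shift, oxa-6π electrocyclization.
5. Ring order: chromene ring (step 2), then pyranone ring C (step 9). C2 forms under equilibrium with no bias from the remote carbinol, so the (2S) diastereomer 23 is taken out and its C2 epimer 22 is re-equilibrated into it.

Assumption: the SMILES is read as (2S) at the flavanone carbon and (R) at the side-chain carbinol; compounds 1, 2, 8, 16 and 17 are bought (8 is the epoxy ester derived from L-serine).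

**Route**

Step 1
Reactants: 1 4-bromo-2-iodophenol; 2 3-chloro-3-methylbut-1-yne
Product: 3 4-bromo-2-iodo-1-[(2-methylbut-3-yn-2-yl)oxy]benzene
Conditions: DBU, CuCl2 (1 mol %), MeCN, 0 °C → rt
Reagents that add atoms: none
Why: Copper-catalysed propargylic etherification of the phenoxide with the tertiary propargylic chloride gives the hindered aryl 1,1-dimethylpropargyl ether without C-alkylation.

Step 2
Reactants: 3 4-bromo-2-iodo-1-[(2-methylbut-3-yn-2-yl)oxy]benzene
Product: 7 6-bromo-8-iodo-2,2-dimethyl-2H-chromene, via allenyl dienone 4 (not isolated), via allenylphenol 5 (not isolated), via quinone methide 6 (not isolated)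
Conditions: 1,2-dichlorobenzene, 160 °C, 4 h
Reagents that add atoms: none
Why: Propargyl Claisen [3,3] rearrangement to the only free ortho position, enolisation, [1,5]-H shift and oxa-6π electrocyclization build the chromene ring in one thermal operation; no stereocentre is formed.

Step 3
Reactants: 7 6-bromo-8-iodo-2,2-dimethyl-2H-chromene; 8 methyl (2R)-oxirane-2-carboxylate
Product: 11 (2R)-1-(6-bromo-2,2-dimethyl-2H-chromen-8-yl)-3-methylbutane-2,3-diol, via arylmagnesium chloride 9 (not isolated), via hydroxy ester 10 (not isolated)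
Conditions: iPrMgCl·LiCl (1.05 equiv), THF, −30 °C; CuI (10 mol %), 8 (1.2 equiv), −40 → −20 °C; MeMgBr (4 equiv), −20 → 0 °C; aq. NH4Cl
Reagents that add atoms: methylmagnesium bromide, C[Mg]Br
Why: Iodine–magnesium exchange is selective over the aryl bromide, the copper-catalysed SN2 opening of the glycidate occurs at its CH2 carbon so the C–O bond of the (R) centre is never broken, and double Grignard addition to the ester alkoxide then gives the tertiary alcohol.

Step 4
Reactants: 11 (2R)-1-(6-bromo-2,2-dimethyl-2H-chromen-8-yl)-3-methylbutane-2,3-diol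
Product: 13 8-[(2R)-2,3-dihydroxy-3-methylbutyl]-2,2-dimethyl-2H-chromene-6-carbaldehyde, via aryllithium dialkoxide 12 (not isolated)
Conditions: n-BuLi (3.2 equiv), THF, −78 °C; DMF (5 equiv), −78 → 0 °C; H2O
Reagents that add atoms: N,N-dimethylformamide, CN(C)C=O
Why: Two equivalents of base mask the hydroxyls as alkoxides, the third effects bromine–lithium exchange, and the aryllithium is formylated by DMF (Bouveault formylation) without touching the stereocentre.

Step 5
Reactants: 13 8-[(2R)-2,3-dihydroxy-3-methylbutyl]-2,2-dimethyl-2H-chromene-6-carbaldehyde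
Product: 15 (2R)-1-(6-formyl-2,2-dimethyl-2H-chromen-8-yl)-3-methylbut-3-en-2-yl acetate, via monoacetate 14 (not isolated)
Conditions: Ac2O (1.1 equiv), DMAP (5 mol %), pyridine/CH2Cl2, 0 °C; then SOCl2 (2 equiv), −10 → 0 °C; aq. NaHCO3
Reagents that add atoms: acetic anhydride, CC(=O)OC(C)=O
Why: Only the secondary hydroxyl is acetylated, and the tertiary chlorosulfite then eliminates toward a methyl group (the other direction would give an enol acetate), giving the isopropenyl group by regioselective dehydration with the secondary C–O bond and its (R) configuration intact.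

Step 6
Reactants: 16 1-(2,4-dihydroxyphenyl)ethan-1-one; 17 tert-butyl (2-methylbut-3-en-2-yl) carbonate
Product: 18 1-{2-hydroxy-4-[(2-methylbut-3-en-2-yl)oxy]phenyl}ethan-1-one
Conditions: Pd(PPh3)4 (2 mol %), THF, 0 °C → rt
Reagents that add atoms: none
Why: Tsuji–Trost O-allylation: zerovalent palladium ionises the tertiary allylic carbonate and the non-chelated 4-phenoxide attacks the more substituted allyl terminus, leaving the hydrogen-bonded 2-hydroxyl untouched.

Step 7
Reactants: 18 1-{2-hydroxy-4-[(2-methylbut-3-en-2-yl)oxy]phenyl}ethan-1-one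
Product: 20 1-[2,4-dihydroxy-3-(3-methylbut-2-en-1-yl)phenyl]ethan-1-one, via cyclohexadienone 19 (not isolated)
Conditions: N,N-diethylaniline, 190 °C, 2 h
Reagents that add atoms: none
Why: Aromatic Claisen [3,3] rearrangement transposes the 1,1-dimethylallyl unit into a prenyl group at C3, the position between the two oxygens that bond fixation in the chelated hydroxy ketone favours, and tautomerisation restores the arene.

Step 8
Reactants: 15 (2R)-1-(6-formyl-2,2-dimethyl-2H-chromen-8-yl)-3-methylbut-3-en-2-yl acetate; 20 1-[2,4-dihydroxy-3-(3-methylbut-2-en-1-yl)phenyl]ethan-1-one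
Product: 21 (2E)-1-[2,4-dihydroxy-3-(3-methylbut-2-en-1-yl)phenyl]-3-{8-[(2R)-2-hydroxy-3-methylbut-3-en-1-yl]-2,2-dimethyl-2H-chromen-6-yl}prop-2-en-1-one
Conditions: KOH (50 % aq.), EtOH, rt, 48 h, Ar; then 1 M HCl to pH 5, 0 °C
Reagents that add atoms: none
Why: Claisen–Schmidt condensation (aldol addition and dehydration) gives the (E)-chalcone while the hydroxide also saponifies the acetate; the carbinol centre has no acidic hydrogen and cannot epimerise.

Step 9
Reactants: 21 (2E)-1-[2,4-dihydroxy-3-(3-methylbut-2-en-1-yl)phenyl]-3-{8-[(2R)-2-hydroxy-3-methylbut-3-en-1-yl]-2,2-dimethyl-2H-chromen-6-yl}prop-2-en-1-one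
Product: 23 (2S)-7-hydroxy-2-{8-[(2R)-2-hydroxy-3-methylbut-3-en-1-yl]-2,2-dimethyl-2H-chromen-6-yl}-8-(3-methylbut-2-en-1-yl)-2,3-dihydro-4H-chromen-4-one, via C2-epimeric flavanone 22 (not isolated)
Conditions: NaOAc (5 equiv), EtOH, reflux, 24 h; preparative HPLC (C18) takes out 23; the unresolved remainder (22 and 21) is returned to the same conditions, 3–4 cycles
Reagents that add atoms: none
Why: Intramolecular oxa-Michael addition of the 2′-phenoxide closes ring C reversibly and without facial bias from the remote (R)-carbinol, so 23 and its C2 epimer 22 form in about equal amounts; 23 is removed by chromatography, while 22 reopens to 21 by retro-Michael reaction under the same conditions and closes again, so repeated cycles convert the unwanted epimer into 23.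

**Compound list**
1 | 4-bromo-2-iodophenol | Oc1ccc(Br)cc1I | starting material
2 | 3-chloro-3-methylbut-1-yne | C#CC(C)(C)Cl | starting material
3 | 4-bromo-2-iodo-1-[(2-methylbut-3-yn-2-yl)oxy]benzene | C#CC(C)(C)Oc1ccc(Br)cc1I | intermediate
4 | 4-bromo-2-iodo-6-(3-methylbuta-1,2-dien-1-yl)cyclohexa-2,4-dien-1-one (allenyl dienone; not isolated) | CC(C)=C=CC1C=C(Br)C=C(I)C1=O | intermediate
5 | 4-bromo-2-iodo-6-(3-methylbuta-1,2-dien-1-yl)phenol (allenylphenol; not isolated) | CC(C)=C=Cc1cc(Br)cc(I)c1O | intermediate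
6 | 4-bromo-2-iodo-6-(3-methylbut-2-en-1-ylidene)cyclohexa-2,4-dien-1-one (quinone methide; not isolated) | CC(C)=CC=C1C=C(Br)C=C(I)C1=O | intermediate
7 | 6-bromo-8-iodo-2,2-dimethyl-2H-chromene | CC1(C)C=Cc2cc(Br)cc(I)c2O1 | intermediate
8 | methyl (2R)-oxirane-2-carboxylate (methyl (R)-glycidate) | COC(=O)[C@H]1CO1 | starting material
9 | (6-bromo-2,2-dimethyl-2H-chromen-8-yl)magnesium chloride (not isolated) | CC1(C)C=Cc2cc(Br)cc([Mg]Cl)c2O1 | intermediate
10 | methyl (2R)-3-(6-bromo-2,2-dimethyl-2H-chromen-8-yl)-2-hydroxypropanoate (formed as its magnesium alkoxide; not isolated) | COC(=O)[C@H](O)Cc1cc(Br)cc2c1OC(C)(C)C=C2 | intermediate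
11 | (2R)-1-(6-bromo-2,2-dimethyl-2H-chromen-8-yl)-3-methylbutane-2,3-diol | CC(C)(O)[C@H](O)Cc1cc(Br)cc2c1OC(C)(C)C=C2 | intermediate
12 | dilithium (2R)-1-(6-lithio-2,2-dimethyl-2H-chromen-8-yl)-3-methylbutane-2,3-diolate (not isolated) | CC(C)(O[Li])[C@H](O[Li])Cc1cc([Li])cc2c1OC(C)(C)C=C2 | intermediate
13 | 8-[(2R)-2,3-dihydroxy-3-methylbutyl]-2,2-dimethyl-2H-chromene-6-carbaldehyde | CC(C)(O)[C@H](O)Cc1cc(C=O)cc2c1OC(C)(C)C=C2 | intermediate
14 | (2R)-1-(6-formyl-2,2-dimethyl-2H-chromen-8-yl)-3-hydroxy-3-methylbutan-2-yl acetate (not isolated) | CC(C)(O)[C@H](OC(C)=O)Cc1cc(C=O)cc2c1OC(C)(C)C=C2 | intermediate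
15 | (2R)-1-(6-formyl-2,2-dimethyl-2H-chromen-8-yl)-3-methylbut-3-en-2-yl acetate | C=C(C)[C@H](OC(C)=O)Cc1cc(C=O)cc2c1OC(C)(C)C=C2 | intermediate
16 | 1-(2,4-dihydroxyphenyl)ethan-1-one | CC(=O)c1ccc(O)cc1O | starting material
17 | tert-butyl (2-methylbut-3-en-2-yl) carbonate | C=CC(C)(C)OC(=O)OC(C)(C)C | starting material
18 | 1-{2-hydroxy-4-[(2-methylbut-3-en-2-yl)oxy]phenyl}ethan-1-one | CC(=O)c1ccc(OC(C)(C)C=C)cc1O | intermediate
19 | 4-acetyl-3-hydroxy-2-(3-methylbut-2-en-1-yl)cyclohexa-3,5-dien-1-one (not isolated) | CC(=O)C1=C(O)C(CC=C(C)C)C(=O)C=C1 | intermediate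
20 | 1-[2,4-dihydroxy-3-(3-methylbut-2-en-1-yl)phenyl]ethan-1-one | CC(=O)c1ccc(O)c(CC=C(C)C)c1O | intermediate
21 | (2E)-1-[2,4-dihydroxy-3-(3-methylbut-2-en-1-yl)phenyl]-3-{8-[(2R)-2-hydroxy-3-methylbut-3-en-1-yl]-2,2-dimethyl-2H-chromen-6-yl}prop-2-en-1-one | C=C(C)[C@H](O)Cc1cc(/C=C/C(=O)c2ccc(O)c(CC=C(C)C)c2O)cc2c1OC(C)(C)C=C2 | intermediate
22 | (2R)-7-hydroxy-2-{8-[(2R)-2-hydroxy-3-methylbut-3-en-1-yl]-2,2-dimethyl-2H-chromen-6-yl}-8-(3-methylbut-2-en-1-yl)-2,3-dihydro-4H-chromen-4-one (C2 epimer of 23; forms in step 9 and is converted into 23 through 21; not isolated) | C=C(C)[C@H](O)Cc1cc([C@H]2CC(=O)c3ccc(O)c(CC=C(C)C)c3O2)cc2c1OC(C)(C)C=C2 | intermediate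
23 | (2S)-7-hydroxy-2-{8-[(2R)-2-hydroxy-3-methylbut-3-en-1-yl]-2,2-dimethyl-2H-chromen-6-yl}-8-(3-methylbut-2-en-1-yl)-2,3-dihydro-4H-chromen-4-one | C=C(C)[C@H](O)Cc1cc([C@@H]2CC(=O)c3ccc(O)c(CC=C(C)C)c3O2)cc2c1OC(C)(C)C=C2 | target

**Totals**
Total step count: 9. Longest linear sequence: 7 (steps 1, 2, 3, 4, 5, 8, 9); steps 6 and 7 make the ring A ketone in parallel.

**Three steps most likely to fail**

Step 9. The two C2 epimers are diastereomers whose stereocentres lie far apart, so they may not resolve on an ordinary stationary phase. The fallback sets out from 21 and replaces chromatographic separation by a crystallization-induced diastereomer transformation. The ring is closed with catalytic piperidine in aqueous methanol at room temperature, from which the flavanone crystallizes, and the mixture is seeded with a small HPLC-pure sample of 23. The solution keeps equilibrating through 21 while one diastereomer leaves as solid. This makes no new compound F0 and comes back at 23.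

Step 5. The telescoped acetylation and dehydration may give tertiary chloride, acetyl migration through an acetoxonium ion, or the enol acetate. The fallback sets out from 13 and drops the acyl group in favour of a silyl ether and a concerted syn-elimination. Selective silylation of the secondary hydroxyl (TESCl, imidazole, DMF, 0 °C) gives 8-[(2R)-3-hydroxy-3-methyl-2-(triethylsilyloxy)butyl]-2,2-dimethyl-2H-chromene-6-carbaldehyde F1. The Burgess reagent (methyl N-(triethylammoniosulfonyl)carbamate, toluene, 60 °C) dehydrates it to 8-[(2R)-3-methyl-2-(triethylsilyloxy)but-3-en-1-yl]-2,2-dimethyl-2H-chromene-6-carbaldehyde F2. AcOH/THF/H2O removes the silyl group to give 8-[(2R)-2-hydroxy-3-methylbut-3-en-1-yl]-2,2-dimethyl-2H-chromene-6-carbaldehyde F3. F3 is condensed with 20 under the conditions of step 8, and the route is rejoined at 21.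

Step 8. The ketone 20 carries a free 4-hydroxyl, and its dianion may condense sluggishly with the electron-rich aldehyde. The fallback sets out from 18 (with 15) and changes the order of events, moving the Claisen rearrangement after the condensation. Ether 18 has only the chelated hydroxyl free and condenses with 15 under KOH/EtOH to (2E)-1-{2-hydroxy-4-[(2-methylbut-3-en-2-yl)oxy]phenyl}-3-{8-[(2R)-2-hydroxy-3-methylbut-3-en-1-yl]-2,2-dimethyl-2H-chromen-6-yl}prop-2-en-1-one F4. Heating F4 (N,N-diethylaniline, 180 °C) effects the aromatic Claisen rearrangement on the chalcone and comes back at 21. Any flavanone formed thermally is harmless because step 9 equilibrates it.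

**Further compounds**
F1 | step 5 | 8-[(2R)-3-hydroxy-3-methyl-2-(triethylsilyloxy)butyl]-2,2-dimethyl-2H-chromene-6-carbaldehyde | CC(C)(O)[C@H](O[Si](CC)(CC)CC)Cc1cc(C=O)cc2c1OC(C)(C)C=C2
F2 | step 5 | 8-[(2R)-3-methyl-2-(triethylsilyloxy)but-3-en-1-yl]-2,2-dimethyl-2H-chromene-6-carbaldehyde | C=C(C)[C@H](O[Si](CC)(CC)CC)Cc1cc(C=O)cc2c1OC(C)(C)C=C2
F3 | step 5 | 8-[(2R)-2-hydroxy-3-methylbut-3-en-1-yl]-2,2-dimethyl-2H-chromene-6-carbaldehyde | C=C(C)[C@H](O)Cc1cc(C=O)cc2c1OC(C)(C)C=C2
F4 | step 8 | (2E)-1-{2-hydroxy-4-[(2-methylbut-3-en-2-yl)oxy]phenyl}-3-{8-[(2R)-2-hydroxy-3-methylbut-3-en-1-yl]-2,2-dimethyl-2H-chromen-6-yl}prop-2-en-1-one | C=C(C)[C@H](O)Cc1cc(/C=C/C(=O)c2ccc(OC(C)(C)C=C)cc2O)cc2c1OC(C)(C)C=C2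
F0 | step 9 | none | none
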